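The data were generated by integration for an exercise; the scatter is artificial.

First end groups are conserved, so the delta run's readings at 50.0 min leave 52.7% of them in some unread form. Links and over-reaction product are therefore no closed pool, and the share asked for is reckoned here from over-reaction product made per link held.

| setting | delta | gamma | Saturday's | Monday's | Sunday's | Tuesday's |
|---|---|---|---|---|---|---|
| first end groups | 28 mM | 14 mM | 28 mM (fed, over 40 min) | 28 mM | 28 mM | 28 mM |
| second end groups | 29.4 mM | 29.4 mM | 29.4 mM | 29.4 mM (fed, over 40 min) | 29.4 mM (in portions, 3, over 40 min) | 29.4 mM |
| remark | run made earlier | run made earlier | all else is in the flask from the start; the feed brings no volume worth counting | all else is in the flask from the start; the feed brings no volume worth counting | first portion at the start, last at 40 min | everything together at the start |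
| time |  |  | 50 min | 50 min | 50 min | 50 min |

| run | time / min | links / % | over-reaction product / % | first end groups / % |
|---|---|---|---|---|
| delta | 2.50 | 16.0 | 1.6 | 79.0 |
| delta | 8.00 | 24.9 | 7.3 | 49.8 |
| delta | 15.0 | 23.6 | 12.8 | 31.1 |
| delta | 20.0 | 22.1 | 16.6 | 23.6 |
| delta | 30.0 | 19.2 | 20.1 | 15.7 |
| delta | 40.0 | 16.4 | 22.7 | 10.6 |
| delta | 50.0 | 15.0 | 24.4 | 7.9 |
| gamma | 0.250 | 2.3 | 0 | 98.3 |
| gamma | 0.833 | 7.0 | 0.4 | 92.5 |
| gamma | 1.33 | 10.5 | 0.4 | 88.0 |
| gamma | 2.00 | 14.6 | 1.8 | 82.4 |
| gamma | 3.00 | 19.8 | 2.9 | 74.8 |
| gamma | 4.00 | 23.5 | 3.5 | 68.5 |
| gamma | 5.00 | 25.8 | 5.1 | 62.2 |

(standard deviation of a reading: 0.3 percentage points)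
- the flask that comes out highest in share of links in links plus over-reaction product, or "all alike" when all lie within 1.5 percentage points (Saturday's / Monday's / Sunday's / Tuesday's / all alike)
- share of links in links plus over-reaction product at the end, Saturday's
- share of links in links plus over-reaction product at the end, Monday's
- share of links in links plus over-reaction product at the end, Sunday's
- share of links in links plus over-reaction product at the end, Tuesday's


Turn the question round. Feeding first end groups can win if over-reaction follows [first end groups]. The gamma run, charged with half as much, would then show 0.5 of the delta run's frequency. That frequency is over-reaction product made per link and per minute (pseudo-first-order), read from the start of each run. It reads 0.0678 /min for gamma and 0.0551 /min for delta, a ratio of 1.23. So this frequency doesn't halve with [first end groups], and it is taken here to follow [second end groups].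

The fall of first end groups in the gamma run, taken per mM of second end groups charged, reads 0.00323 /mM/min, and this reading serves here as the pick-up of second end groups. In Monday's, [second end groups] climbs from nothing toward feed rate over pick-up, with [first end groups] taken as near half its charge. The mean is estimated at about half that steady value, 8.13 mM. The turnovers of a link, frequency per mM times mean [second end groups] times time, come to 0.937 for Monday's: with links taken as roughly level, this turnover count gives a share near 1/(1+count), 51.6%. Sunday's portions are counted the same. Saturday's is taken to keep about 0.7 of its second end groups, so its estimated count is 2.37, more turnovers than Monday's. Tuesday's has the charges of the delta run, whose last readings give 38.1%.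

The forecast gives Saturday's first, with 50%, then Monday's 41%, Sunday's 39%, Tuesday's 38%, holding that “Both steps scale with A”.

The flasks give Sunday's first: Saturday's 41.1%, Monday's 52.3%, Sunday's 55.0%, Tuesday's 36.9%.

    second end groups + links → over-reaction product (k = 2.65 /M/min)
    first end groups + second end groups → links + by-product (k = 3.29 /M/min)
    first end groups + links → side product (k = 3.54 /M/min)

Monday's reckoned 51.6% stands against 52.3%, and its mean [second end groups] over 40 min was 7.07 mM against the reckoned 8.13 mM. The count holds no side product. Yet the gap between Sunday's and Tuesday's, 18 percentage points, shrinks to 8.2 points without the step from first end groups + links to side product.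

For the neighbour of Sunday's charged with 18 mM of second end groups, the count scales down to 0.574, a share of 63.5%. That flask gives 71.7%.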